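## Analysis of the target

The target 18 is a cyclohexene in which C1 carries the benzoyloxymethyl carbon C7 and is doubly bonded to C2 (vinylic H), while C3 to C6 are four contiguous oxygenated stereocentres, (3R,4S,5R,6R). With the ring drawn C1→C6 clockwise, O3 lies on the upper (β) face and O4, O5 and O6 all lie on the lower (α) face: an all-cis triad with one trans neighbour. Only O7 (primary, allylic) and O5 (secondary) are benzoylated; O3, O4 and O6 are free. The O5 benzoate sits between two cis hydroxyls and can migrate under base, and the allylic carbinols at C3 and C6 make the ring prone to dehydration and aromatisation under forcing acid. The difficulty is to set four adjacent stereocentres on a flexible ring with no quaternary anchor, and then to acylate exactly one of four secondary oxygens. The strategy rests on two structural facts: the cis triad O4/O5/O6 is what an endo cycloaddition of a cis-dioxygenated two-carbon unit (C5–C6) to a C1–C4 diene oxygenated at C4 produces, and the C3 hydroxyl next to C1=C2 is what remains when a C2–C3 epoxide is opened by a C1 anion stabilised by C7 at the ester level.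

## Retrosynthetic reasoning

Acyl groups and protection. The last bonds cut in 18 are not skeletal. The free 3,4-diol is masked as the trans-fused diacetal of 17, so that only a brief acid treatment is needed at the end. The O5 benzoate is traced to the cis-5,6-diol 15 through the cyclic orthoester 16, because an orthoester opens to the axial ester and, with the ring locked by the diacetal, O5 is the axial oxygen. The O7 benzoate is cut back to triol 14, where the primary hydroxyl is distinguished kinetically.

Oxidation level of C7 and the diacetal. Triol 14 comes from ester 13 by hydride reduction. C7 is kept as an ester until then because the ester makes the relay below possible. The diacetal of 13 is placed on tetraol 12, whose only trans-diequatorial pair is O3/O4. Tetraol 12 arises from 11 by transesterification, which removes the auxiliary and the carbonate together.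

Transposition. The C3–O bond and the C1=C2 alkene of 11 are traced to the C2–C3 epoxide 10, opened by deprotonation at C1. This exchanges an acidic C–H for a stereodefined allylic alcohol and moves the alkene into conjugation. The epoxide comes from alkene 9 by epoxidation on the face away from the four cis substituents, which is what places O3 trans to O4.

Key disconnection. In 9 the bonds C1–C6 and C4–C5 are cut. They flank the cis-dioxygenated C5–C6 unit, so the cut releases the symmetric two-carbon dienophile 8 and the linear dienyl ester 7. No other pair of ring bonds removes four stereocentres at once or leaves a symmetric partner, which also means there is no regiochemical issue. The forward reaction has to be endo (all-cis triad and cis ester) and has to select one face of the diene, which is the task of the mandelate on O4.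

Diene. The methyl ester 7 is traced through acid 6 to aldehyde 5, so that the C7 oxidation level is adjusted before the cycloaddition. The enol ester bond of 5 is cut to the dienolate salt 2 and the acyl chloride 4. Salt 2 contains the five-carbon all-trans chain and is obtained by opening the pyridine ring of the N-sulfonate 1. Chloride 4 is made from the commercial acid 3.

## Alternatives that were turned down

Alternative 1: The ring is cut at C1–C6 and C2–C3, so that C1, C2 and C7 come from 2-bromoacrolein A2 and C3–C6 from furan A1, whose oxygen ends up bridging C3 and C6.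
- Forward key step: A1 and A2 combine at low temperature under a catalytic amount of the tryptophan-derived boron Lewis acid (4R)-2-butyl-4-(1H-indol-3-ylmethyl)-3-(4-methylbenzenesulfonyl)-1,3,2-oxazaborolidin-5-one A3. The product is the exo-formyl adduct 2-bromo-7-oxabicyclo[2.2.1]hept-5-ene-2-carbaldehyde A4.
- For: with A3 the enantiocontrol is catalytic, of predictable sense and exerted at low temperature. This is clearly stronger than a stoichiometric auxiliary at 140 °C. In A4 the carbon C7 is already present at the aldehyde level, and dehydrobromination would give C1=C2 directly.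
- Against: A4 fixes only the two bridgehead centres, and the single bridging oxygen can serve as O3 or as O6 but not both. Exo dihydroxylation of C4=C5 would place O4 and O5 cis to the bridge. That suits O6 but means O3 must be introduced by substitutive cleavage of the C3–O bond with inversion, in competition with cleavage at C6–O. Both positions are allylic to the same enal and nothing in the structure tells them apart. A2 and A4 are also labile (polymerisation, cycloreversion to A1).
- Comparison: three stereo-defining operations would follow the key step, against one (the epoxidation of 9) in the chosen route, where the cycloaddition itself delivers the O4/O5/O6 triad. The chosen route gives up certainty of absolute control for a shorter path after the key step.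

Alternative 2: The C2–C3 bond is cut as an aldol between a C1 ketone and a C3 aldehyde that are both released from the sugar enol ether methyl 3-O-benzoyl-6-deoxy-2,4-bis-O-(methoxymethyl)-α-D-ribo-hex-5-enopyranoside A5.
- Forward key step: the exocyclic enol ether of A5 is hydrated by catalytic Hg(OCOCF3)2 A6 (divalent mercury) in aqueous acetone. The hemiacetal opens and the keto aldehyde closes to 5-O-benzoyl-3-hydroxy-4,6-bis(methoxymethoxy)cyclohexanone A7, a Ferrier carbocyclization.
- For: the all-cis triad and the absolute configuration are taken from the sugar, and in A7 the oxygen O5 is already benzoylated and distinguished from O4 and O6. On both points this is stronger than the chosen route, which must induce the absolute configuration and differentiate O5 late.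
- Against: A5 is many steps from an inexpensive sugar, because it needs three different O-substituents, a 6-deoxy-5-ene and an inversion at the sugar C3. A7 lacks C7 and has C1 as a ketone, so a one-carbon homologation with a regiodefined C1=C2 must follow, on a β-hydroxy ketone that readily loses exactly the C3 oxygen by E1cB. The C3 configuration arises in the aldol under substrate control that is not secure for this series. The base-sensitive O5 benzoate would have to survive all of it, and the toxic mercury salt A6 is needed.
- Comparison: the chosen route forms the ring, C7 and the triad in one step from commodity materials, and creates C3–O and C1=C2 together in the epoxide relay. It should be markedly shorter.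

Alternative 3: The C1–C6 bond is cut as the aldol half of a Morita–Baylis–Hillman reaction within the acyclic D-lyxo-configured enoate aldehyde methyl (E)-4-O-(tert-butyldimethylsilyl)-5,6-O-isopropylidene-7-oxohept-2-enoate A8.
- Forward key step: PMe3 A9 adds to C2 of the enoate of A8. The C1 enolate adds to the C6 aldehyde, and loss of A9 gives methyl 3-O-TBS-4,5-O-isopropylidene-6-hydroxycyclohex-1-ene-1-carboxylate A10.
- For: in A10 the alkene C1=C2 and C7 at the ester level arise directly, with no transposition. C3, C4 and C5 come from the chiral pool, so the absolute configuration is secure, which is stronger than the chosen route on that point.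
- Against: only one C–C bond and one stereocentre are made. That centre (C6, which must end cis to O5) is set in a reversible aldol step under substrate control alone. The α-alkoxy aldehyde of A8 can epimerise at C5 or eliminate under the Lewis-basic conditions. A8 needs three differentiated oxygens and both chain ends adjusted, and the acetonide carried into A10 ties O4 to O5, which must later be told apart, so the benzoate problem is not avoided.
- Comparison: the late protecting-group work is about equal. The chosen route offers convergence instead: two C–C bonds, the ring and four stereocentres from two components in one step.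

Key step: step 6

Remark on notation: ring compounds keep the locants of the target (C1 bears C7, C2 is the vinylic carbon). β is the face of O3 in the target and α is the face of O4, O5 and O6.

The route is written for the mandelate enantiomer that leaves open the diene face leading to 9 as drawn. The sense of induction must be confirmed on the first batch.

## Route

Step 1
Reactants: 1 sulfur trioxide–pyridine complex (pyridinium-1-sulfonate)
Product: 2 potassium (1E,3E)-5-oxopenta-1,3-dien-1-olate (glutaconaldehyde potassium salt)
Conditions: KOH, H2O, −20 → 40 °C; recrystallisation (MeOH)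
Reagents that add atoms: potassium hydroxide, [K+].[OH-]
Why: Hydroxide adds at C2 of the N-sulfonylpyridinium ring, the ring opens and the N-sulfonyl imine is hydrolysed, leaving the all-trans C5 dialdehyde enolate; this Zincke-type pyridinium ring opening is the standard preparation of the salt.

Step 2
Reactants: 3 2-methoxy-2-phenylacetic acid (O-methylmandelic acid, enantiomer chosen for 9)
Product: 4 2-methoxy-2-phenylacetyl chloride
Conditions: (COCl)2, DMF (cat.), CH2Cl2, 0 °C → rt; concentrate, use crude
Reagents that add atoms: oxalyl chloride, O=C(Cl)C(Cl)=O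
Why: Acyl chloride formation through the Vilsmeier-type chloroiminium from catalytic DMF; low temperature and the absence of amine base should keep the α-centre from racemising through the ketene.

Step 3
Reactants: 2 glutaconaldehyde potassium salt; 4 2-methoxy-2-phenylacetyl chloride
Product: 5 (1E,3E)-5-oxopenta-1,3-dien-1-yl 2-methoxy-2-phenylacetate
Conditions: THF, 18-crown-6 (cat.), −20 → 0 °C
Reagents that add atoms: none
Why: O-acylation of the ambident dienolate by a hard acyl chloride gives the enol ester; the all-trans geometry of the salt is carried into the (E,E)-dienal, and the preformed enolate makes an amine base unnecessary.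

Step 4
Reactants: 5 (1E,3E)-5-oxopenta-1,3-dien-1-yl 2-methoxy-2-phenylacetate
Product: 6 (2E,4E)-5-[(2-methoxy-2-phenylacetyl)oxy]penta-2,4-dienoic acid
Conditions: NaClO2, NaH2PO4, 2-methylbut-2-ene, t-BuOH/H2O, 0 °C → rt
Reagents that add atoms: sodium chlorite, [Na+].[O-]Cl=O
Why: Pinnick oxidation converts the dienal to the acid under mildly acidic buffer; the alkene scavenger traps hypochlorous acid, so the enol ester and the diene should remain intact.

Step 5
Reactants: 6 (2E,4E)-5-[(2-methoxy-2-phenylacetyl)oxy]penta-2,4-dienoic acid
Product: 7 methyl (2E,4E)-5-[(2-methoxy-2-phenylacetyl)oxy]penta-2,4-dienoate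
Conditions: TMSCHN2, PhMe/MeOH (4:1), 0 °C
Reagents that add atoms: (trimethylsilyl)diazomethane, C[Si](C)(C)C=[N+]=[N-]
Why: O-Methylation of the carboxylic acid with a diazoalkane under neutral conditions, which avoids the acid or base that would cleave the enol ester.

Step 6
Reactants: 7 methyl (2E,4E)-5-[(2-methoxy-2-phenylacetyl)oxy]penta-2,4-dienoate; 8 vinylene carbonate (1,3-dioxol-2-one)
Product: 9 methyl (1R,4S,5S,6R)-4-[(2-methoxy-2-phenylacetyl)oxy]-5,6-(carbonyldioxy)cyclohex-2-ene-1-carboxylate (ester, O4, O5 and O6 all α)
Conditions: 8 (8 equiv, neat), BHT (cat.), sealed tube, 140 °C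
Reagents that add atoms: none
Why: Diels–Alder reaction: a concerted, thermally allowed [4+2] cycloaddition in which the s-cis (E,E)-diene and the cis-alkene both react suprafacially and C1–C6 and C4–C5 form in one step. The closest known reactions are the thermal addition of vinylene carbonate to (E,E)-1,4-diacyloxybuta-1,3-dienes, which gives the all-cis adduct, and cycloadditions of 1-(O-methylmandeloyloxy)dienes in which the ester differentiates the diene faces. The cyclohexene ring is closed by intermolecular annulation of a four-carbon and a two-carbon component through two new σ bonds. C1 and C4 come out cis because both diene termini are E; C5 and C6 are cis because the dienophile is a cyclic Z-alkene. The relation between the two pairs is set by the endo transition state, in which the carbonate ring lies under C2–C3 of the diene, so that O5 and O6 end cis to O4 and to the ester. The absolute configuration is set by the mandelate (in the antipode that leads to 9), whose preferred conformation (methoxy eclipsing the ester carbonyl, phenyl over one diene face) should leave the other face open to 8. The step needs endo over exo selectivity and one π-face; regiochemistry is not an issue because 8 is symmetric. The push–pull diene is only moderately reactive, hence neat excess dienophile, a radical inhibitor and heat.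

Step 7
Reactants: 9 all-cis cycloadduct
Product: 10 methyl 2β,3β-epoxy-4α-[(2-methoxy-2-phenylacetyl)oxy]-5α,6α-(carbonyldioxy)cyclohexane-1α-carboxylate
Conditions: m-CPBA, 4,4'-thiobis(6-tert-butyl-3-methylphenol) (cat.), ClCH2CH2Cl, 70 °C
Reagents that add atoms: m-chloroperoxybenzoic acid, OOC(=O)c1cccc(Cl)c1
Why: Prilezhaev epoxidation; the four α substituents block the lower face, so oxygen should be delivered to the β face of C2=C3, which sets C2 and C3; the alkene is deactivated by its allylic ester and acyloxy groups, hence heating with a radical inhibitor.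

Step 8
Reactants: 10 β-epoxide
Product: 11 methyl 3β-hydroxy-4α-[(2-methoxy-2-phenylacetyl)oxy]-5α,6α-(carbonyldioxy)cyclohex-1-ene-1-carboxylate
Conditions: DBU (1.1 equiv), CH2Cl2, −20 → 0 °C
Reagents that add atoms: none
Why: E1cB epoxide opening: the amidine removes the C1 proton α to the ester and the enolate expels the strained C2–O bond, giving the conjugated ester with O3 retained on the β face, trans to O4; the oxirane oxygen should be a better β-nucleofuge than the carbonate oxygen at C6 because its departure releases ring strain, and the reaction is quenched as soon as 10 is consumed.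

Step 9
Reactants: 11 allylic alcohol
Product: 12 methyl (3R,4S,5R,6R)-3,4,5,6-tetrahydroxycyclohex-1-ene-1-carboxylate (3β,4α,5α,6α)
Conditions: K2CO3 (cat.), MeOH, 0 °C → rt; acidic ion-exchange resin (H+ form)
Reagents that add atoms: none
Why: Base-catalysed transesterification (Zemplén-type methanolysis) removes the mandelate and opens the cyclic carbonate; the methyl ester exchanges degenerately and the enoate no longer has an acidic C1 proton.

Step 10
Reactants: 12 tetraol methyl ester
Product: 13 methyl 3β,4α-O-[(2S,3S)-2,3-dimethoxybutane-2,3-diyl]-3,4,5α,6α-tetrahydroxycyclohex-1-ene-1-carboxylate (3,4-butane-2,3-diacetal; O5 and O6 free)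
Conditions: 2,2,3,3-tetramethoxybutane, CSA (cat.), MeOH, reflux
Reagents that add atoms: 2,2,3,3-tetramethoxybutane, COC(C)(OC)C(C)(OC)OC
Why: Butane-2,3-diacetal formation under thermodynamic control selects trans-diequatorial vicinal diols, because only they give a trans-fused dioxane with both methoxy groups axial; O3/O4 is the only trans pair, and the same anomeric preference sets both acetal centres (S,S).

Step 11
Reactants: 13 diacetal ester
Product: 14 3β,4α-O-[(2S,3S)-2,3-dimethoxybutane-2,3-diyl]-1-(hydroxymethyl)cyclohex-1-ene-3,4,5α,6α-tetrol (O5, O6 and O7 free)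
Conditions: i-Bu2AlH (6 equiv), CH2Cl2/THF, −78 → −20 °C; aq. KNaC4H4O6
Reagents that add atoms: none
Why: 1,2-Reduction of the conjugated ester to the allylic alcohol by an aluminium hydride; the excess covers the two free hydroxyls and the acetal is inert at low temperature.

Step 12
Reactants: 14 triol
Product: 15 [3β,4α-O-((2S,3S)-2,3-dimethoxybutane-2,3-diyl)-3,4,5α,6α-tetrahydroxycyclohex-1-en-1-yl]methyl benzoate (O5 and O6 free)
Conditions: BzCl (1.05 equiv), 2,4,6-collidine, CH2Cl2, −40 °C
Reagents that add atoms: benzoyl chloride, O=C(Cl)c1ccccc1
Why: Kinetically selective acylation of the primary allylic hydroxyl over the two secondary ones (O5 axial, O6 beside the trisubstituted alkene) at low temperature with a weak base.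

Step 13
Reactants: 15 7-O-benzoate diol
Product: 17 [5α-benzoyloxy-3β,4α-O-((2S,3S)-2,3-dimethoxybutane-2,3-diyl)-3,4,6α-trihydroxycyclohex-1-en-1-yl]methyl benzoate, via cyclic 5,6-orthobenzoate 16 (not isolated)
Conditions: PhC(OMe)3, CSA (cat.), MeCN, rt; then AcOH/H2O (4:1), rt
Reagents that add atoms: trimethyl orthobenzoate, COC(OC)(OC)c1ccccc1; water, O
Why: Cyclic orthoester formation on the cis-5,6-diol and mild acid hydrolysis; the orthoacid opens to the axial ester and equatorial alcohol, and with the ring locked by the trans-fused diacetal O5 is axial and O6 pseudoequatorial, so the benzoate should land on O5; the orthoester carbon of 16 is a transient, uncontrolled stereocentre.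

Step 14
Reactants: 17 diacetal dibenzoate
Product: 18 [(3R,4S,5R,6R)-5-(benzoyloxy)-3,4,6-trihydroxycyclohex-1-en-1-yl]methyl benzoate (target)
Conditions: TFA/H2O (9:1), 0 °C → rt; co-evaporation with PhMe
Reagents that add atoms: none
Why: Acid hydrolysis of the diacetal; benzoates tolerate aqueous trifluoroacetic acid and acid-catalysed acyl migration is slow, so a short exposure should free O3 and O4 without moving the O5 benzoate.

## Compound list

1 | sulfur trioxide–pyridine complex (pyridinium-1-sulfonate) | [O-]S(=O)(=O)[n+]1ccccc1 | starting material
2 | potassium (1E,3E)-5-oxopenta-1,3-dien-1-olate | [K+].[O-]/C=C/C=C/C=O | intermediate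
3 | 2-methoxy-2-phenylacetic acid (one enantiomer; mandelate stereocentre left unspecified in the SMILES of 3–7, 9–11 and F1–F5) | OC(=O)C(OC)c1ccccc1 | starting material
4 | 2-methoxy-2-phenylacetyl chloride | ClC(=O)C(OC)c1ccccc1 | intermediate
5 | (1E,3E)-5-oxopenta-1,3-dien-1-yl 2-methoxy-2-phenylacetate | O=C/C=C/C=C/OC(=O)C(OC)c1ccccc1 | intermediate
6 | (2E,4E)-5-[(2-methoxy-2-phenylacetyl)oxy]penta-2,4-dienoic acid | OC(=O)/C=C/C=C/OC(=O)C(OC)c1ccccc1 | intermediate
7 | methyl (2E,4E)-5-[(2-methoxy-2-phenylacetyl)oxy]penta-2,4-dienoate | COC(=O)/C=C/C=C/OC(=O)C(OC)c1ccccc1 | intermediate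
8 | vinylene carbonate (1,3-dioxol-2-one) | O=C1OC=CO1 | starting material
9 | methyl (1R,4S,5S,6R)-4-[(2-methoxy-2-phenylacetyl)oxy]-5,6-(carbonyldioxy)cyclohex-2-ene-1-carboxylate | COC(=O)[C@@H]1C=C[C@H](OC(=O)C(OC)c2ccccc2)[C@@H]3OC(=O)O[C@H]13 | intermediate
10 | methyl 2β,3β-epoxy-4α-[(2-methoxy-2-phenylacetyl)oxy]-5α,6α-(carbonyldioxy)cyclohexane-1α-carboxylate | COC(=O)[C@@H]1[C@H]4O[C@H]4[C@H](OC(=O)C(OC)c2ccccc2)[C@@H]3OC(=O)O[C@H]13 | intermediate
11 | methyl 3β-hydroxy-4α-[(2-methoxy-2-phenylacetyl)oxy]-5α,6α-(carbonyldioxy)cyclohex-1-ene-1-carboxylate | COC(=O)C1=C[C@@H](O)[C@H](OC(=O)C(OC)c2ccccc2)[C@@H]3OC(=O)O[C@H]13 | intermediate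
12 | methyl (3R,4S,5R,6R)-3,4,5,6-tetrahydroxycyclohex-1-ene-1-carboxylate | COC(=O)C1=C[C@@H](O)[C@H](O)[C@H](O)[C@@H]1O | intermediate
13 | methyl 3β,4α-O-[(2S,3S)-2,3-dimethoxybutane-2,3-diyl]-3,4,5α,6α-tetrahydroxycyclohex-1-ene-1-carboxylate | COC(=O)C1=C[C@H]4O[C@](C)(OC)[C@@](C)(OC)O[C@@H]4[C@H](O)[C@@H]1O | intermediate
14 | 3β,4α-O-[(2S,3S)-2,3-dimethoxybutane-2,3-diyl]-1-(hydroxymethyl)cyclohex-1-ene-3,4,5α,6α-tetrol | OCC1=C[C@H]4O[C@](C)(OC)[C@@](C)(OC)O[C@@H]4[C@H](O)[C@@H]1O | intermediate
15 | [3β,4α-O-((2S,3S)-2,3-dimethoxybutane-2,3-diyl)-3,4,5α,6α-tetrahydroxycyclohex-1-en-1-yl]methyl benzoate | O=C(OCC1=C[C@H]4O[C@](C)(OC)[C@@](C)(OC)O[C@@H]4[C@H](O)[C@@H]1O)c1ccccc1 | intermediate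
16 | cyclic 5α,6α-(methoxy)(phenyl)methylidene orthoester of 15 (mixture at the orthoester carbon) | O=C(OCC1=C[C@H]4O[C@](C)(OC)[C@@](C)(OC)O[C@@H]4[C@@H]5OC(OC)(c6ccccc6)O[C@H]15)c1ccccc1 | intermediate
17 | [5α-benzoyloxy-3β,4α-O-((2S,3S)-2,3-dimethoxybutane-2,3-diyl)-3,4,6α-trihydroxycyclohex-1-en-1-yl]methyl benzoate | O=C(OCC1=C[C@H]4O[C@](C)(OC)[C@@](C)(OC)O[C@@H]4[C@H](OC(=O)c2ccccc2)[C@@H]1O)c1ccccc1 | intermediate
18 | [(3R,4S,5R,6R)-5-(benzoyloxy)-3,4,6-trihydroxycyclohex-1-en-1-yl]methyl benzoate | O=C(OCC1=C[C@@H](O)[C@H](O)[C@H](OC(=O)c2ccccc2)[C@@H]1O)c1ccccc1 | target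

## Step count and least certain steps

Total: 14 steps. Longest linear sequence: 13 steps (steps 1 and 3–14 from 1, or steps 2–14 from 3).

Step 6 (key step).
- What may go wrong: the cycloaddition may be slow enough that thermal loss of the allylic mandelate from the adduct (1,4-elimination, then aromatisation) and polymerisation of 8 compete. The mandelate may also discriminate the diene faces only weakly at 140 °C, and endo selectivity may erode. The first adjustment is hydrostatic pressure (12–15 kbar, 25–40 °C), which accelerates the reaction without heat.
- Fallback: if facial bias stays poor, the auxiliary is used as a resolving handle instead of a directing group. Setting out from 7 and 8, the cycloaddition is run for conversion only. The product 9 and its facial diastereomer methyl (1S,4R,5R,6S)-4-[(2-methoxy-2-phenylacetyl)oxy]-5,6-(carbonyldioxy)cyclohex-2-ene-1-carboxylate F1 differ in the ring configuration but share that of the acyl group. They are therefore diastereomers and can be separated by crystallisation or chromatography, which returns to the route at 9 as a single isomer.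

Step 8.
- What may go wrong: the C1 enolate has a second β-oxygen, the carbonate oxygen on C6, and its expulsion would destroy the C6 centre. Prolonged exposure to base can also isomerise the γ-hydroxy enoate to a γ-keto ester.
- Fallback: the epoxide is replaced by a leaving group that a carbonate cannot rival; this detour also bypasses step 7. Setting out from 9, catalytic OsO4 with N-methylmorpholine N-oxide (acetone/H2O) should dihydroxylate the open β face to methyl 2β,3β-dihydroxy-4α-[(2-methoxy-2-phenylacetyl)oxy]-5α,6α-(carbonyldioxy)cyclohexane-1α-carboxylate F2. SOCl2/Et3N then gives the 2β,3β-cyclic sulfite F3, and RuCl3 (cat.)/NaIO4 oxidises it to the 2β,3β-cyclic sulfate F4. DBU in THF at 0 °C should open F4 by E1cB at C2 to the 3β-O-sulfate (hydrogen sulfate) of 11 F5. Catalytic H2SO4 with one equivalent of water in THF cleaves the sulfate monoester with retention and returns to the route at 11.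

Step 13.
- What may go wrong: the orthoester may open toward the O6 benzoate if the ring is less firmly locked than assumed, the benzoate may drift between O5 and O6, and step 12 may over-acylate.
- Fallback: a differentiation that does not depend on the axial/equatorial argument. Setting out from 14, (t-Bu)2Si(OTf)2 with 2,6-lutidine should bridge the primary O7 and the allylic O6 as the six-membered 6α,7-O-(di-tert-butylsilylene) derivative of 14 F6, leaving only O5 free. BzCl/DMAP/pyridine gives the 5α-O-benzoyl-6α,7-O-(di-tert-butylsilylene) derivative F7. HF·pyridine in THF releases the 5α-O-benzoyl-6α,7-diol F8. Primary-selective benzoylation (BzCl, 2,4,6-collidine, −40 °C) then returns to the route at 17.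

## Further compounds

F1 | step 6 | methyl (1S,4R,5R,6S)-4-[(2-methoxy-2-phenylacetyl)oxy]-5,6-(carbonyldioxy)cyclohex-2-ene-1-carboxylate | COC(=O)[C@H]1C=C[C@@H](OC(=O)C(OC)c2ccccc2)[C@H]3OC(=O)O[C@@H]13
F2 | step 8 | methyl 2β,3β-dihydroxy-4α-[(2-methoxy-2-phenylacetyl)oxy]-5α,6α-(carbonyldioxy)cyclohexane-1α-carboxylate | COC(=O)[C@@H]1[C@@H](O)[C@@H](O)[C@H](OC(=O)C(OC)c2ccccc2)[C@@H]3OC(=O)O[C@H]13
F3 | step 8 | 2β,3β-cyclic sulfite of F2 (mixture at sulfur) | COC(=O)[C@@H]1[C@H]4OS(=O)O[C@H]4[C@H](OC(=O)C(OC)c2ccccc2)[C@@H]3OC(=O)O[C@H]13
F4 | step 8 | 2β,3β-cyclic sulfate of F2 | COC(=O)[C@@H]1[C@H]4OS(=O)(=O)O[C@H]4[C@H](OC(=O)C(OC)c2ccccc2)[C@@H]3OC(=O)O[C@H]13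
F5 | step 8 | 3β-O-sulfate (hydrogen sulfate) of 11 | COC(=O)C1=C[C@@H](OS(=O)(=O)O)[C@H](OC(=O)C(OC)c2ccccc2)[C@@H]3OC(=O)O[C@H]13
F6 | step 13 | 6α,7-O-(di-tert-butylsilylene) derivative of 14 | CC(C)(C)[Si]1(C(C)(C)C)OCC2=C[C@H]4O[C@](C)(OC)[C@@](C)(OC)O[C@@H]4[C@H](O)[C@@H]2O1
F7 | step 13 | 5α-O-benzoyl-6α,7-O-(di-tert-butylsilylene) derivative of 14 | CC(C)(C)[Si]1(C(C)(C)C)OCC2=C[C@H]4O[C@](C)(OC)[C@@](C)(OC)O[C@@H]4[C@H](OC(=O)c3ccccc3)[C@@H]2O1
F8 | step 13 | 5α-O-benzoyl derivative of 14 (O6 and O7 free) | OCC1=C[C@H]4O[C@](C)(OC)[C@@](C)(OC)O[C@@H]4[C@H](OC(=O)c2ccccc2)[C@@H]1O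
A1 | alternative 1 | furan | c1ccoc1
A2 | alternative 1 | 2-bromoacrolein (2-bromoprop-2-enal) | C=C(Br)C=O
A3 | alternative 1 | (4R)-2-butyl-4-(1H-indol-3-ylmethyl)-3-(4-methylbenzenesulfonyl)-1,3,2-oxazaborolidin-5-one | CCCCB1OC(=O)[C@@H](Cc2c[nH]c3ccccc23)N1S(=O)(=O)c1ccc(C)cc1
A4 | alternative 1 | 2-bromo-7-oxabicyclo[2.2.1]hept-5-ene-2-carbaldehyde (exo-formyl) | O=C[C@]1(Br)C[C@H]2C=C[C@@H]1O2
A5 | alternative 2 | methyl 3-O-benzoyl-6-deoxy-2,4-bis-O-(methoxymethyl)-α-D-ribo-hex-5-enopyranoside | C=C1O[C@H](OC)[C@H](OCOC)[C@H](OC(=O)c2ccccc2)[C@@H]1OCOC
A6 | alternative 2 | Hg(OCOCF3)2 | [Hg+2].[O-]C(=O)C(F)(F)F.[O-]C(=O)C(F)(F)F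
A7 | alternative 2 | 5-O-benzoyl-3-hydroxy-4,6-bis(methoxymethoxy)cyclohexanone | O=C1C[C@@H](O)[C@H](OCOC)[C@H](OC(=O)c2ccccc2)[C@@H]1OCOC
A8 | alternative 3 | methyl (E)-4-O-(tert-butyldimethylsilyl)-5,6-O-isopropylidene-7-oxohept-2-enoate (D-lyxo) | COC(=O)/C=C/[C@@H](O[Si](C)(C)C(C)(C)C)[C@@H]1OC(C)(C)O[C@@H]1C=O
A9 | alternative 3 | PMe3 | CP(C)C
A10 | alternative 3 | methyl 3-O-TBS-4,5-O-isopropylidene-6-hydroxycyclohex-1-ene-1-carboxylate | COC(=O)C1=C[C@@H](O[Si](C)(C)C(C)(C)C)[C@@H]2OC(C)(C)O[C@@H]2[C@@H]1O
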